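**Plan**
- Ring numbering: C1 (allylic CHOAc), C2=C3(Me), C4, C5, C6=C7(CO2H), C8, C9 (CHOAc), C10 (CH-iPr). The ring-cis C2=C3(Me) olefin next to the C1 carbinol corresponds to a Z-3-iodoallylic alcohol, and the C4–C5 ethylene link to the C6=C7 enoate corresponds to the terminal vinyl group of a 2-substituted penta-2,4-dienoate. The only ring bond cut is therefore C3–C4 (hydroboration, then intramolecular B-alkyl Suzuki–Miyaura coupling).
- Chain cuts, in retrosynthetic order: C6=C7 (phosphonate olefination with acrolein), C7–C8 (phosphonoacetate alkylated by a C8 triflate), C1–C2 (propynyl Grignard on a Weinreb amide), C9–C10 (aldol).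
- Forward: aldol, ynone, anti-diol, Z-iodoalkene, phosphonate, dienoate. The single ten-membered ring closes last at C3–C4, followed by desilylation, diacetylation and ester cleavage.
- Stereochemistry: C9 and C10 come from the syn-aldol of the (S)-benzyloxazolidinone isovaleryl imide, and C1 from hydroxyl-directed 1,3-anti reduction of the ynone. The Z C2=C3 olefin comes from trans-hydroalumination/iodination and the E C6=C7 olefin from the Horner–Wadsworth–Emmons reaction.
- The acid is kept as its tert-butyl ester until both hydroxyls are acetylated, because a free C9 hydroxyl would otherwise close an α-alkylidene-γ-lactone onto C7.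

Key step: step 12

Remark: (4-methoxybenzyloxy)acetaldehyde is taken as a purchasable aldehyde; the PMB ether is preferred to a benzyl ether because it must later be removed in the presence of the alkenyl iodide.

**Step 1**
Reactants: 1 (S)-4-benzyl-2-oxazolidinone; 2 isovaleryl chloride
Product: 3 (S)-4-benzyl-3-(3-methylbutanoyl)oxazolidin-2-one
Conditions: n-BuLi, THF, −78 °C; then 2, −78 to 0 °C
Reagents that add atoms: none
Why: N-acylation of the lithiated oxazolidinone by an acid chloride is the standard route to such imides and creates no stereocentre.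

**Step 2**
Reactants: 3 (S)-4-benzyl-3-(3-methylbutanoyl)oxazolidin-2-one; 4 (4-methoxybenzyloxy)acetaldehyde
Product: 6 (S)-4-benzyl-3-[(2S,3S)-3-hydroxy-4-(4-methoxybenzyloxy)-2-(propan-2-yl)butanoyl]oxazolidin-2-one, via Z-dibutylboron enolate 5 (not isolated)
Conditions: n-Bu2BOTf, Et3N, CH2Cl2, 0 °C; then 4, −78 to 0 °C; pH 7 buffer, MeOH, H2O2, 0 °C
Reagents that add atoms: none
Why: Evans syn-aldol reaction, in which the Z-boron enolate reacts through a closed Zimmerman–Traxler chair on the face away from the benzyl group, which should set C10 and C9 (2S,3S in 6) in the required syn relationship.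

**Step 3**
Reactants: 6 the aldol imide
Product: 7 (2S,3S)-3-hydroxy-N-methoxy-4-(4-methoxybenzyloxy)-N-methyl-2-(propan-2-yl)butanamide
Conditions: MeNHOMe·HCl, AlMe3, CH2Cl2, −20 to 0 °C; aqueous potassium sodium tartrate work-up
Reagents that add atoms: N,O-dimethylhydroxylamine hydrochloride, CNOC.Cl
Why: Weinreb transamidation with the aluminium amide, in which the free β-hydroxyl (as its aluminium alkoxide) should direct attack to the exocyclic carbonyl despite the α-isopropyl group and release the auxiliary without touching C9 or C10.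

**Step 4**
Reactants: 7 the Weinreb amide; 8 1-propynylmagnesium bromide
Product: 9 (5S,6S)-6-hydroxy-7-(4-methoxybenzyloxy)-5-(propan-2-yl)hept-2-yn-4-one
Conditions: 8 (3.5 equiv), THF, −78 to 0 °C; aqueous NH4Cl
Reagents that add atoms: none
Why: Grignard acylation at a Weinreb amide, where the first equivalent forms the magnesium alkoxide and the chelated tetrahedral adduct should survive until work-up, preventing over-addition and enolisation at C10.

**Step 5**
Reactants: 9 the β-hydroxy ynone
Product: 10 (2S,3R,4S)-1-(4-methoxybenzyloxy)-3-(propan-2-yl)hept-5-yne-2,4-diol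
Conditions: Me4NBH(OAc)3, MeCN/AcOH (1:1), −30 °C
Reagents that add atoms: none
Why: Evans–Saksena reduction, in which the C9 hydroxyl exchanges onto boron and delivers hydride intramolecularly through a chair transition state with the CH2OPMB group equatorial, which should give the 1,3-anti diol and so set C1 (4S in 10).

**Step 6**
Reactants: 10 the propargylic anti-diol
Product: 12 (2S,3R,4S,5Z)-6-iodo-1-(4-methoxybenzyloxy)-3-(propan-2-yl)hept-5-ene-2,4-diol, via cyclic alkenylalanate 11 (not isolated)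
Conditions: NaAlH2(OCH2CH2OMe)2, THF, 0 °C to rt; EtOAc; then I2, THF, −78 to 0 °C
Reagents that add atoms: iodine, II
Why: Alkoxide-directed trans-hydroalumination of a propargylic alcohol puts hydride on C2 and aluminium on C3 in a five-membered alanate, and iodinolysis with retention should give only the Z-3-iodoallylic alcohol.

**Step 7**
Reactants: 12 the iodo diol
Product: 13 (2S,3R,4S,5Z)-2,4-bis(tert-butyldimethylsilyloxy)-6-iodo-1-(4-methoxybenzyloxy)-3-(propan-2-yl)hept-5-ene
Conditions: TBSOTf, 2,6-lutidine, CH2Cl2, −78 to 0 °C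
Reagents that add atoms: tert-butyldimethylsilyl triflate, CC(C)(C)[Si](C)(C)OS(=O)(=O)C(F)(F)F
Why: Silylation with the silyl triflate and a hindered base is the standard method for crowded secondary alcohols and leaves the alkenyl iodide and PMB ether untouched.

**Step 8**
Reactants: 13 the bis-silyl PMB ether
Product: 14 (2S,3R,4S,5Z)-2,4-bis(tert-butyldimethylsilyloxy)-6-iodo-3-(propan-2-yl)hept-5-en-1-ol
Conditions: DDQ, CH2Cl2/pH 7 buffer (10:1), 0 °C
Reagents that add atoms: none
Why: Oxidative PMB cleavage with DDQ under buffered conditions is selective for the electron-rich benzyl ether and tolerates silyl ethers and the alkenyl iodide, which hydrogenolysis would not.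

**Step 9**
Reactants: 14 the primary alcohol
Product: 15 (2S,3R,4S,5Z)-2,4-bis(tert-butyldimethylsilyloxy)-6-iodo-3-(propan-2-yl)hept-5-en-1-yl trifluoromethanesulfonate
Conditions: Tf2O, 2,6-lutidine, CH2Cl2, −78 °C; cold aqueous work-up, used at once without chromatography
Reagents that add atoms: triflic anhydride, O=S(=O)(OS(=O)(=O)C(F)(F)F)C(F)(F)F
Why: Triflation of a primary alcohol at low temperature gives the most reactive leaving group available, needed because SN2 displacement at C8 is slowed by the adjacent silyloxy-bearing carbon.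

**Step 10**
Reactants: 15 the C8 triflate; 16 tert-butyl diethylphosphonoacetate
Product: 17 tert-butyl (4R,5S,6S,7Z)-4,6-bis(tert-butyldimethylsilyloxy)-2-(diethoxyphosphoryl)-8-iodo-5-(propan-2-yl)non-7-enoate (both C2 epimers)
Conditions: 16 (2.5 equiv), NaH, 15-crown-5, THF/DMF, 0 °C; then 15, 0 °C to rt
Reagents that add atoms: none
Why: C-alkylation of the sodium phosphonoacetate anion by a primary triflate is a known SN2 route to α-substituted phosphonoacetates from β-oxygenated electrophiles, and the weakly basic anion should not eliminate the triflate or the alkenyl iodide; the new phosphonate-bearing centre is lost in the next step.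

**Step 11**
Reactants: 17 the α-substituted phosphonoacetate; 18 acrolein
Product: 19 tert-butyl (2E)-2-[(2R,3S,4S,5Z)-2,4-bis(tert-butyldimethylsilyloxy)-6-iodo-3-(propan-2-yl)hept-5-en-1-yl]penta-2,4-dienoate
Conditions: NaH, THF, 0 °C; then 18, −78 to 0 °C
Reagents that add atoms: none
Why: Horner–Wadsworth–Emmons olefination of an α-alkyl phosphonoacetate with an enal should give the E (tiglate-type) trisubstituted enoate with the vinyl group trans to the bulky tert-butyl ester, through reversible addition and the less crowded oxaphosphetane.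

**Step 12**
Reactants: 19 the open-chain iodo dienoate
Product: 21 tert-butyl (1E,5Z,7R,8S,9R)-7,9-bis(tert-butyldimethylsilyloxy)-5-methyl-8-(propan-2-yl)cyclodeca-1,5-diene-1-carboxylate, via B-alkyl-9-BBN borane 20 (not isolated)
Conditions: 9-BBN dimer, THF, 0 °C to rt; then slow syringe-pump addition to Pd(dppf)Cl2, AsPh3, Cs2CO3, DMF/THF/H2O, 50 °C, final concentration about 2 mM
Reagents that add atoms: none
Why: 9-BBN should add anti-Markovnikov and only to the monosubstituted C4=C5 vinyl terminus of the dienoate, since the ester-deactivated trisubstituted C6=C7 olefin and the trisubstituted iodoalkene react far more slowly, placing boron on C4 as the homoallylic borane 20. Zerovalent palladium, formed in the flask from the divalent precatalyst Pd(dppf)Cl2, then inserts into the C3–I bond with retention of the Z geometry, the base-activated borate transfers its primary alkyl group to palladium, and reductive elimination forms C3–C4. The closest known reaction type is the B-alkyl Suzuki–Miyaura macrocyclisation of an ω-boryl alkenyl iodide. The ten-membered carbocycle closes by C(sp2)–C(sp3) reductive elimination from an eleven-membered palladacycle, palladium being extruded in the ring-forming event. No stereocentre is created, and both olefin geometries are carried over unchanged from 19. The step needs chemoselective hydroboration and ring closure in preference to oligomerisation, which the steric demand of 9-BBN, slow addition at high dilution and a chain pre-bent by two cis-trisubstituted olefins and the bulky protected triad should provide, while the wide-bite-angle dppf ligand favours reductive elimination over β-hydride loss.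

**Step 13**
Reactants: 21 the macrocyclic bis-silyl ether
Product: 22 tert-butyl (1E,5Z,7R,8S,9R)-7,9-dihydroxy-5-methyl-8-(propan-2-yl)cyclodeca-1,5-diene-1-carboxylate
Conditions: HF·pyridine, pyridine, THF, 0 °C to rt
Reagents that add atoms: none
Why: Buffered fluoride desilylation removes both secondary silyl ethers without forming an alkoxide, and the hindered tert-butyl ester should resist γ-lactonisation by the freed C9 hydroxyl under these non-basic conditions.

**Step 14**
Reactants: 22 the diol ester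
Product: 23 tert-butyl (1E,5Z,7R,8S,9R)-7,9-diacetoxy-5-methyl-8-(propan-2-yl)cyclodeca-1,5-diene-1-carboxylate
Conditions: Ac2O, pyridine, DMAP, CH2Cl2, 0 °C to rt
Reagents that add atoms: acetic anhydride, CC(=O)OC(C)=O
Why: DMAP-catalysed acylation esterifies both secondary alcohols with retention and removes the lactonisation risk before the acid is unmasked.

**Step 15**
Reactants: 23 the diacetate tert-butyl ester
Product: 25 (1E,5Z,7R,8S,9R)-7,9-diacetoxy-5-methyl-8-(propan-2-yl)cyclodeca-1,5-diene-1-carboxylic acid (CNP0172943.1), via trimethylsilyl ester 24 (not isolated)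
Conditions: TMSOTf, 2,6-lutidine, CH2Cl2, 0 °C; then pH 5 aqueous work-up
Reagents that add atoms: none
Why: Silyl triflate-mediated dealkylation of a tert-butyl ester (carbonyl O-silylation, loss of the tert-butyl cation as isobutene, hydrolysis of the silyl ester on work-up) runs under buffered aprotic conditions that should spare both acetates, which protic acid or hydroxide would endanger.

**Compound list**
1 | (S)-4-benzyl-2-oxazolidinone | O=C1N[C@@H](Cc2ccccc2)CO1 | starting material
2 | isovaleryl chloride (3-methylbutanoyl chloride) | CC(C)CC(=O)Cl | starting material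
3 | (S)-4-benzyl-3-(3-methylbutanoyl)oxazolidin-2-one | CC(C)CC(=O)N1[C@@H](Cc2ccccc2)COC1=O | intermediate
4 | (4-methoxybenzyloxy)acetaldehyde | O=CCOCc1ccc(OC)cc1 | starting material
5 | Z-dibutylboron enolate of imide 3 (enolate oxygen cis to isopropyl) | CC(C)/C=C(\OB(CCCC)CCCC)N1[C@@H](Cc2ccccc2)COC1=O | intermediate
6 | (S)-4-benzyl-3-[(2S,3S)-3-hydroxy-4-(4-methoxybenzyloxy)-2-(propan-2-yl)butanoyl]oxazolidin-2-one | COc1ccc(COC[C@@H](O)[C@H](C(C)C)C(=O)N2[C@@H](Cc3ccccc3)COC2=O)cc1 | intermediate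
7 | (2S,3S)-3-hydroxy-N-methoxy-4-(4-methoxybenzyloxy)-N-methyl-2-(propan-2-yl)butanamide | COc1ccc(COC[C@@H](O)[C@H](C(C)C)C(=O)N(C)OC)cc1 | intermediate
8 | 1-propynylmagnesium bromide | CC#C[Mg]Br | starting material
9 | (5S,6S)-6-hydroxy-7-(4-methoxybenzyloxy)-5-(propan-2-yl)hept-2-yn-4-one | COc1ccc(COC[C@@H](O)[C@H](C(C)C)C(=O)C#CC)cc1 | intermediate
10 | (2S,3R,4S)-1-(4-methoxybenzyloxy)-3-(propan-2-yl)hept-5-yne-2,4-diol | COc1ccc(COC[C@@H](O)[C@H](C(C)C)[C@H](O)C#CC)cc1 | intermediate
11 | disodium cyclic alkenylalanate from 10 (five-membered ring through O on C1, Al and C3; the C9 oxygen carried as a hydridoaluminate) | COc1ccc(COC[C@@H](O[AlH-](OCCOC)OCCOC)[C@H](C(C)C)[C@@H]2O[Al-](OCCOC)(OCCOC)C(C)=C2)cc1.[Na+].[Na+] | intermediate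
12 | (2S,3R,4S,5Z)-6-iodo-1-(4-methoxybenzyloxy)-3-(propan-2-yl)hept-5-ene-2,4-diol | COc1ccc(COC[C@@H](O)[C@H](C(C)C)[C@H](O)/C=C(/C)I)cc1 | intermediate
13 | (2S,3R,4S,5Z)-2,4-bis(tert-butyldimethylsilyloxy)-6-iodo-1-(4-methoxybenzyloxy)-3-(propan-2-yl)hept-5-ene | COc1ccc(COC[C@@H](O[Si](C)(C)C(C)(C)C)[C@H](C(C)C)[C@H](O[Si](C)(C)C(C)(C)C)/C=C(/C)I)cc1 | intermediate
14 | (2S,3R,4S,5Z)-2,4-bis(tert-butyldimethylsilyloxy)-6-iodo-3-(propan-2-yl)hept-5-en-1-ol | OC[C@@H](O[Si](C)(C)C(C)(C)C)[C@H](C(C)C)[C@H](O[Si](C)(C)C(C)(C)C)/C=C(/C)I | intermediate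
15 | (2S,3R,4S,5Z)-2,4-bis(tert-butyldimethylsilyloxy)-6-iodo-3-(propan-2-yl)hept-5-en-1-yl trifluoromethanesulfonate | O=S(=O)(OC[C@@H](O[Si](C)(C)C(C)(C)C)[C@H](C(C)C)[C@H](O[Si](C)(C)C(C)(C)C)/C=C(/C)I)C(F)(F)F | intermediate
16 | tert-butyl diethylphosphonoacetate | CCOP(=O)(CC(=O)OC(C)(C)C)OCC | starting material
17 | tert-butyl (4R,5S,6S,7Z)-4,6-bis(tert-butyldimethylsilyloxy)-2-(diethoxyphosphoryl)-8-iodo-5-(propan-2-yl)non-7-enoate (C2 epimers) | CCOP(=O)(OCC)C(C[C@@H](O[Si](C)(C)C(C)(C)C)[C@H](C(C)C)[C@H](O[Si](C)(C)C(C)(C)C)/C=C(/C)I)C(=O)OC(C)(C)C | intermediate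
18 | acrolein | C=CC=O | starting material
19 | tert-butyl (2E)-2-[(2R,3S,4S,5Z)-2,4-bis(tert-butyldimethylsilyloxy)-6-iodo-3-(propan-2-yl)hept-5-en-1-yl]penta-2,4-dienoate | C=C/C=C(/C(=O)OC(C)(C)C)C[C@@H](O[Si](C)(C)C(C)(C)C)[C@H](C(C)C)[C@H](O[Si](C)(C)C(C)(C)C)/C=C(/C)I | intermediate
20 | B-alkyl-9-BBN borane from 19 (boron on C4, the former terminal vinyl carbon) | C1CC2CCCC(C1)B2CC/C=C(/C(=O)OC(C)(C)C)C[C@@H](O[Si](C)(C)C(C)(C)C)[C@H](C(C)C)[C@H](O[Si](C)(C)C(C)(C)C)/C=C(/C)I | intermediate
21 | tert-butyl (1E,5Z,7R,8S,9R)-7,9-bis(tert-butyldimethylsilyloxy)-5-methyl-8-(propan-2-yl)cyclodeca-1,5-diene-1-carboxylate | CC(C)(C)[Si](C)(C)O[C@@H]1/C=C(/C)CC/C=C(/C(=O)OC(C)(C)C)C[C@@H](O[Si](C)(C)C(C)(C)C)[C@@H]1C(C)C | intermediate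
22 | tert-butyl (1E,5Z,7R,8S,9R)-7,9-dihydroxy-5-methyl-8-(propan-2-yl)cyclodeca-1,5-diene-1-carboxylate | O[C@@H]1/C=C(/C)CC/C=C(/C(=O)OC(C)(C)C)C[C@@H](O)[C@@H]1C(C)C | intermediate
23 | tert-butyl (1E,5Z,7R,8S,9R)-7,9-diacetoxy-5-methyl-8-(propan-2-yl)cyclodeca-1,5-diene-1-carboxylate | CC(=O)O[C@@H]1/C=C(/C)CC/C=C(/C(=O)OC(C)(C)C)C[C@@H](OC(C)=O)[C@@H]1C(C)C | intermediate
24 | trimethylsilyl (1E,5Z,7R,8S,9R)-7,9-diacetoxy-5-methyl-8-(propan-2-yl)cyclodeca-1,5-diene-1-carboxylate | CC(=O)O[C@@H]1/C=C(/C)CC/C=C(/C(=O)O[Si](C)(C)C)C[C@@H](OC(C)=O)[C@@H]1C(C)C | intermediate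
25 | (1E,5Z,7R,8S,9R)-7,9-diacetoxy-5-methyl-8-(propan-2-yl)cyclodeca-1,5-diene-1-carboxylic acid (CNP0172943.1) | CC(=O)O[C@@H]1/C=C(/C)CC/C=C(/C(=O)O)C[C@@H](OC(C)=O)[C@@H]1C(C)C | target

**Step count**
Total steps: 15. Longest linear sequence: 15 steps (from 1 and 2 to 25; the route is fully linear).

**Steps most likely to fail**

Step 12. Intermolecular coupling may outrun closure of the strained ten-membered ring, and the alkylborane or alkylpalladium may be lost to protodeboronation or β-hydride elimination. The fallback sets out from phosphonate 17 and keeps the C3–C4 Suzuki bond but makes it intermolecularly, closing the ring at C6=C7 instead. Acrolein diethyl acetal is hydroborated with 9-BBN to the 9-(3,3-diethoxypropyl)-9-BBN borane F1. F1 is coupled with the alkenyl iodide of 17 (Pd(dppf)Cl2, AsPh3, Cs2CO3, DMF/THF/H2O) to give the acetal phosphonate F2. Mild acid hydrolysis (aqueous AcOH, THF) releases the aldehyde phosphonate F3. An intramolecular Horner–Wadsworth–Emmons reaction under Masamune–Roush conditions (LiCl, DBU, MeCN, high dilution) then closes the ring and returns to the route at 21.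

Step 15. The silyl triflate may ionise the C1 allylic acetate, or dealkylation of the conjugated ester may stall. The fallback sets out from 21 and exchanges the ester for a fluoride-labile one before the acetates are in place. TMSOTf and 2,6-lutidine convert 21 through the bis-silyl ether trimethylsilyl ester F4 (hydrolysed on work-up) into the bis-silyl ether acid F5. F5 is esterified with 2-(trimethylsilyl)ethanol (EDC, DMAP) to the 2-(trimethylsilyl)ethyl ester F6. HF·pyridine gives the diol 2-(trimethylsilyl)ethyl ester F7, and Ac2O, pyridine and DMAP give the diacetate 2-(trimethylsilyl)ethyl ester F8. TBAF in THF at 0 °C then removes the ester under non-acidic conditions and returns to the route at 25.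

Step 5. Facial selectivity of the internal hydride delivery may be poor, because the alkynyl group is small and the isopropyl group sits axial in the chelated chair; the hydroxy ynone may also cyclise. The fallback sets out from 9 and replaces substrate control by catalyst control. The C9 hydroxyl is silylated (TBSOTf, 2,6-lutidine) to the silyloxy ynone F9. Noyori transfer hydrogenation with RuCl[(S,S)-TsDPEN](p-cymene) in isopropanol should give the (4S)-propargylic alcohol F10. Hydroalumination with NaAlH2(OCH2CH2OMe)2 gives the cyclic alkenylalanate F11 (not isolated), and iodination gives the Z-iodoallylic alcohol F12. A second silylation with TBSOTf returns to the route at 13.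

**Further compounds**
F1 | step 12 | 9-(3,3-diethoxypropyl)-9-borabicyclo[3.3.1]nonane | CCOC(CCB1C2CCCC1CCC2)OCC
F2 | step 12 | tert-butyl (4R,5S,6R,7Z)-4,6-bis(tert-butyldimethylsilyloxy)-2-(diethoxyphosphoryl)-11,11-diethoxy-8-methyl-5-(propan-2-yl)undec-7-enoate | CCOP(=O)(OCC)C(C[C@@H](O[Si](C)(C)C(C)(C)C)[C@H](C(C)C)[C@H](O[Si](C)(C)C(C)(C)C)/C=C(/C)CCC(OCC)OCC)C(=O)OC(C)(C)C
F3 | step 12 | tert-butyl (4R,5S,6R,7Z)-4,6-bis(tert-butyldimethylsilyloxy)-2-(diethoxyphosphoryl)-8-methyl-11-oxo-5-(propan-2-yl)undec-7-enoate | CCOP(=O)(OCC)C(C[C@@H](O[Si](C)(C)C(C)(C)C)[C@H](C(C)C)[C@H](O[Si](C)(C)C(C)(C)C)/C=C(/C)CCC=O)C(=O)OC(C)(C)C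
F4 | step 15 | trimethylsilyl (1E,5Z,7R,8S,9R)-7,9-bis(tert-butyldimethylsilyloxy)-5-methyl-8-(propan-2-yl)cyclodeca-1,5-diene-1-carboxylate | CC(C)(C)[Si](C)(C)O[C@@H]1/C=C(/C)CC/C=C(/C(=O)O[Si](C)(C)C)C[C@@H](O[Si](C)(C)C(C)(C)C)[C@@H]1C(C)C
F5 | step 15 | (1E,5Z,7R,8S,9R)-7,9-bis(tert-butyldimethylsilyloxy)-5-methyl-8-(propan-2-yl)cyclodeca-1,5-diene-1-carboxylic acid | CC(C)(C)[Si](C)(C)O[C@@H]1/C=C(/C)CC/C=C(/C(=O)O)C[C@@H](O[Si](C)(C)C(C)(C)C)[C@@H]1C(C)C
F6 | step 15 | 2-(trimethylsilyl)ethyl (1E,5Z,7R,8S,9R)-7,9-bis(tert-butyldimethylsilyloxy)-5-methyl-8-(propan-2-yl)cyclodeca-1,5-diene-1-carboxylate | CC(C)(C)[Si](C)(C)O[C@@H]1/C=C(/C)CC/C=C(/C(=O)OCC[Si](C)(C)C)C[C@@H](O[Si](C)(C)C(C)(C)C)[C@@H]1C(C)C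
F7 | step 15 | 2-(trimethylsilyl)ethyl (1E,5Z,7R,8S,9R)-7,9-dihydroxy-5-methyl-8-(propan-2-yl)cyclodeca-1,5-diene-1-carboxylate | O[C@@H]1/C=C(/C)CC/C=C(/C(=O)OCC[Si](C)(C)C)C[C@@H](O)[C@@H]1C(C)C
F8 | step 15 | 2-(trimethylsilyl)ethyl (1E,5Z,7R,8S,9R)-7,9-diacetoxy-5-methyl-8-(propan-2-yl)cyclodeca-1,5-diene-1-carboxylate | CC(=O)O[C@@H]1/C=C(/C)CC/C=C(/C(=O)OCC[Si](C)(C)C)C[C@@H](OC(C)=O)[C@@H]1C(C)C
F9 | step 5 | (5S,6S)-6-(tert-butyldimethylsilyloxy)-7-(4-methoxybenzyloxy)-5-(propan-2-yl)hept-2-yn-4-one | COc1ccc(COC[C@@H](O[Si](C)(C)C(C)(C)C)[C@H](C(C)C)C(=O)C#CC)cc1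
F10 | step 5 | (2S,3R,4S)-2-(tert-butyldimethylsilyloxy)-1-(4-methoxybenzyloxy)-3-(propan-2-yl)hept-5-yn-4-ol | COc1ccc(COC[C@@H](O[Si](C)(C)C(C)(C)C)[C@H](C(C)C)[C@H](O)C#CC)cc1
F11 | step 5 | sodium cyclic alkenylalanate from F10 (five-membered ring through O on C1, Al and C3) | COc1ccc(COC[C@@H](O[Si](C)(C)C(C)(C)C)[C@H](C(C)C)[C@@H]2O[Al-](OCCOC)(OCCOC)C(C)=C2)cc1.[Na+]
F12 | step 5 | (2S,3R,4S,5Z)-2-(tert-butyldimethylsilyloxy)-6-iodo-1-(4-methoxybenzyloxy)-3-(propan-2-yl)hept-5-en-4-ol | COc1ccc(COC[C@@H](O[Si](C)(C)C(C)(C)C)[C@H](C(C)C)[C@H](O)/C=C(/C)I)cc1
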